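## Structural features

Dielsianone is an achiral benzil: an ethane-1,2-dione with a 4-methoxyphenyl ring on one carbonyl and C6 of a 2,2-dimethyl-2H-chromene on the other. The pyran ring (O1, C2 with two methyl groups, C3=C4) is fused to benzene ring A through C4a and C8a. Ring A is pentasubstituted: C4a carries the pyran carbon, C5 a hydroxyl, C6 the dicarbonyl chain, C7 hydrogen, C8 a methoxy group and C8a the ring oxygen. There is no stereocentre, so no stereocentres stand next to each other; every selectivity question is one of regiochemistry. The fragile groups are the 1,2-diketone (nucleophiles, hydroxide, peroxides), the styrene-like C3=C4 bond (acid, electrophiles) and the para-related C5–OH/C8–OMe pair, which oxidants can take to a quinone. The real difficulty is ring A: its three oxygens must be told apart, the acyl group must sit next to the C5 hydroxyl, and the pyran must close on the C8a oxygen although the C5 oxygen also flanks C4a. The key step uses the fact that the run C5–C4a–C8a–C8 (O, C, O, O) is the carbon chain of a 2-prenylated 4-methoxyacetoacetic ester, while C6–C7 is the two-carbon unit of a terminal alkynyl ketone. The hydrogen bond from C5–OH to the C6 carbonyl, which arises from that construction, later distinguishes the two phenols when the pyran ring is closed.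

## Logic of the disconnections

**18 to 16.** The O1–C2 bond is cut and C3=C4 is returned to a prenyl chain on C4a beside a free C8a hydroxyl. A 2,2-dimethyl-2H-chromene fused to a phenol is the direct product of dehydrogenative cyclisation of an ortho-prenylphenol, and the cut keeps the sensitive chromene alkene out of every earlier step. The gain is one ring and one fragile double bond fewer. The forward step must form 17 on the C8a oxygen, which the C5–OH···O=C6 hydrogen bond of 16 should ensure, and must not oxidise the para-methoxyphenol further.

**16 to 7 and 13.** The ring bonds C8–C7 and C5–C6 are cut, after the phenols are re-silylated and the aryl ketone re-masked (15) and methanol is added back across C5 and C8 (14). Ring A is the true problem, and this cut divides it into a four-carbon piece holding the prenyl group and all three oxygens in order, and a two-carbon piece holding the whole dicarbonyl chain. One ring, two C–C bonds and five substituents fall away together, and both pieces are acyclic. The forward step must bond C8 to the hydrogen-bearing alkyne carbon, must cyclise rather than add to the carbonyl, must expel the C5 methoxy group on aromatisation, and must tolerate one acidic work-up that spares the prenyl group.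

**7 through 5 to 4.** The two O–Si bonds are cut in turn (through 6), since 7 is the doubly enolised, doubly silylated form of a β-keto ester. The gain is a stable, storable 1,3-dicarbonyl compound. The first silylation needs only an amine base. The second needs kinetic deprotonation at the methoxymethyl carbon, not at the prenyl methylene, and 7 cannot be stored.

**4 to 1 and 2.** The bond between the future C4a and the prenyl methylene is cut (through 3). C4a corresponds to the most acidic carbon of 1, and placing the prenyl group before ring A exists avoids any question of where an arene would be prenylated. The gain is two commercial compounds. The forward step must stop at monoalkylation on carbon.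

**13 to 10 and 11.** The bond between the ketone carbon and the alkyne is cut (through 12), an acyl cation equivalent plus an acetylide. The gain is a commercial Grignard reagent. The forward step must deliver one ethynyl group only and release a terminal ynone without conjugate addition of the amine set free.

**10 through 9 to 8.** The amide C–N bond and the two ketal C–O bonds are cut. The ketal leaves a single carbonyl for the acetylide and later keeps the diene away from a vicinal dicarbonyl. The gain is a commercial keto ester in which both carbonyl carbons are already joined to the anisyl ring. The forward steps must ketalise a ketone conjugated to a donor arene and aminolyse an ester on a fully substituted carbon.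

## Other disconnections considered

**Alternative 1:** The cut falls on the two C–C bonds flanking the dicarbonyl unit (C6–CO and CO–C1′). The key-step product would be the methoxymethyl ether A1, 1-[8-methoxy-5-(methoxymethoxy)-2,2-dimethyl-2H-chromen-6-yl]-2-(4-methoxyphenyl)ethane-1,2-dione.
- Forward step: the chromene A2 (8-methoxy-5-(methoxymethoxy)-2,2-dimethyl-2H-chromene) would be lithiated at C6 by n-butyllithium A3 under direction of the C5 acetal oxygen. The aryllithium would add once to 1,4-dimethylpiperazine-2,3-dione A4, and 4-methoxyphenylmagnesium bromide A5 would add to the other amide carbonyl. Acid would collapse both adducts to A1, and mild acid would then remove the acetal to give 18.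
- In favour: it is convergent, the diketone appears without any oxidation, and the pyran ring is in place early, so no late oxidant meets the para-methoxyphenol.
- Against: the ring A problem is moved, not solved. A2 must be built on a methoxy-substituted hydroquinone core where two hydroxyls compete for annulation and protection. Lithiation must choose C6 over C7 (next to the methoxy group). The final acid step must spare the chromene alkene.
- Comparison: on mechanism it is the better of the two, since directed ortho-metalation and sequential addition to a cyclic oxamide are more predictable than the cycloaromatisation of an untried diene. On step economy it is about equal (some four steps to A2, then two). On structure the chosen plan is stronger, because five ring A substituents arise in fixed order from acyclic pieces with no positional selectivity on a polyoxygenated arene.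

**Alternative 2:** The cut is C5–C6, with ring A traced back to a four-membered ring. The key-step product would be the stilbene phenol A6, (E)-5-isopropoxy-4-methoxy-2-(4-methoxystyryl)phenol.
- Forward step: heating the cyclobutenone A7 (3-isopropoxy-4-methoxy-4-[(1E,3E)-4-(4-methoxyphenyl)buta-1,3-dienyl]cyclobut-2-en-1-one) would open the ring conrotatorily with the methoxy group turning outward. The resulting dienylketene would close by 6π electrocyclisation onto the near double bond and tautomerise to A6.
- In favour: the conditions are neutral and reagent-free, and the para relation of C5–OH and C8–OMe arises automatically.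
- Against: A6 lacks three features of the target. Its side chain is an alkene, not a diketone; C4a carries hydrogen; the C8a oxygen carries an isopropyl group. The alkene would have to be oxidised next to a free phenol, which invites oxidative closure to a 2-arylbenzofuran. The isopropyl ether would have to be cleaved beside two methyl ethers, and a propargyl ether Claisen sequence would still be needed for the pyran. A7 itself requires a squaric ester derivative, a dienyl metal reagent and O-methylation of a tertiary alkoxide.
- Comparison: on regiochemical certainty it is the better, since every oxygen position is written into the four-membered ring and does not depend on orbital coefficients. On mechanism it is equal in economy of bond formation. On step economy it is clearly worse, roughly twice as long. On structure it builds only three of the five ring A substituents.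

**Alternative 3:** The cut is C4–C3 and C2–O1 of the pyran ring. The key-step product would be the 4-methoxychroman A8, 1-(5-hydroxy-4,8-dimethoxy-2,2-dimethylchroman-6-yl)-2-(4-methoxyphenyl)ethane-1,2-dione (racemic).
- Forward step: the salicylaldehyde A9 (1-(3-formyl-2,4-dihydroxy-5-methoxyphenyl)-2-(4-methoxyphenyl)ethane-1,2-dione) would be treated with Sc(OTf)3 A10 and trimethyl orthoformate A11. The resulting methoxy-substituted ortho-quinone methide, in its oxocarbenium form, would be trapped by isobutene A12 in a polar [4+2] reaction that puts the gem-dimethyl carbon on oxygen. Acid-induced loss of methanol from A8 would then give 18.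
- In favour: two pyran bonds form at once from a cheap gas, and no oxidant is used. On this point it is better than the DDQ step of the chosen plan.
- Against: it addresses the pyran ring only. A9 still needs ring A with its diketone, made by a cycloaromatisation of the chosen kind or otherwise, plus a formylation between two hydroxyls. The aldehyde is flanked by two phenols, and only chelation of the C5 hydroxyl biases which oxygen closes. The Lewis acid and orthoester could also ketalise the diketone.
- Comparison: on regiochemistry it is equal, since the same two oxygens compete in both plans. On step economy it is worse: formylation, annulation and elimination replace one step. On structure it is complementary to the chosen plan, not a rival for ring A.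

Key step: step 7

**Remarks on the chemistry**
- Assumption: the aryl keto ester is taken as its commercial methyl ester 8, so that ketalisation in methanol cannot exchange the ester group.
- The alkene geometries of 3, 5, 6 and 7 and the transient stereocentres of 4, 12 and 14 are erased later; one isomer of each is drawn.
- Atom mapping of step 7, checked against 18: C1, C2, C3, C4 of 7 become C5, C4a, C8a, C8, and the alkyne carbons C3 and C4 of 13 become C6 and C7. No structure needed correction.
- Design points for the precursors: 7 is made under argon and used crude and in excess; 13 is released by an inverse acidic quench and used fresh; step 7 is run without any Lewis acid.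

## Route

Step 1
Reactants: 1 methyl 4-methoxyacetoacetate; 2 prenyl bromide
Product: 4 methyl 2-(2-methoxyacetyl)-5-methylhex-4-enoate (racemic), via sodium enolate 3 (not isolated)
Conditions: NaH, THF, 0 °C; then 2, 0 °C → rt
Reagents that add atoms: none
Why: Acetoacetic ester alkylation: one equivalent of NaH removes only the hydrogen between the two carbonyl groups, and the soft enolate 3 attacks the allylic bromide on carbon in an SN2 reaction; a slight excess of 1 over 2 holds back double alkylation.

Step 2
Reactants: 4 methyl 2-(2-methoxyacetyl)-5-methylhex-4-enoate
Product: 5 methyl (2E)-4-methoxy-2-(3-methylbut-2-enyl)-3-(trimethylsilyloxy)but-2-enoate (either alkene isomer serves)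
Conditions: Me3SiCl, Et3N, PhMe, rt
Reagents that add atoms: chlorotrimethylsilane, C[Si](C)(C)Cl
Why: Silyl enol ether formation by soft enolisation of a β-keto ester; the ester-conjugated enol ether is the thermodynamically preferred regioisomer, and any non-conjugated isomer would be carried by step 3 to the same diene.

Step 3
Reactants: 5 methyl (2E)-4-methoxy-2-(3-methylbut-2-enyl)-3-(trimethylsilyloxy)but-2-enoate
Product: 7 1,4-dimethoxy-2-(3-methylbut-2-enyl)-1,3-bis(trimethylsilyloxy)buta-1,3-diene (1Z,3Z isomer drawn), via lithium dienolate 6 (not isolated)
Conditions: LiN(iPr)2, THF, −78 °C; then Me3SiCl, −78 °C → rt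
Reagents that add atoms: chlorotrimethylsilane, C[Si](C)(C)Cl
Why: Standard two-stage preparation of a 1-alkoxy-1,3-bis(silyloxy)diene: the amide base removes a hydrogen of the methoxymethyl group, the only position vinylogously conjugated to the ester, and 6 is silylated on the ester oxygen; LiCl is filtered off under argon and crude 7 goes straight into step 7.

Step 4
Reactants: 8 methyl 4-methoxybenzoylformate
Product: 9 methyl 2,2-dimethoxy-2-(4-methoxyphenyl)acetate
Conditions: HC(OMe)3, MeOH, H2SO4 (cat.), reflux
Reagents that add atoms: trimethyl orthoformate, COC(OC)OC; methanol, CO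
Why: Acid-catalysed ketalisation of the keto group of an α-keto ester, driven by the orthoformate as water scavenger; the anisyl group stabilises the oxocarbenium intermediate and the methyl ester matches the solvent.

Step 5
Reactants: 9 methyl 2,2-dimethoxy-2-(4-methoxyphenyl)acetate
Product: 10 N,2,2-trimethoxy-2-(4-methoxyphenyl)-N-methylacetamide
Conditions: MeNHOMe·HCl, iPrMgCl, THF, −20 → 0 °C
Reagents that add atoms: N,O-dimethylhydroxylamine hydrochloride, CNOC.Cl
Why: Weinreb amide synthesis from an ester: iPrMgCl turns the amine salt into its chloromagnesium amide, which attacks the ester carbonyl activated by two α-methoxy groups; there is no α-hydrogen and the ketal is inert to base.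

Step 6
Reactants: 10 N,2,2-trimethoxy-2-(4-methoxyphenyl)-N-methylacetamide; 11 ethynylmagnesium bromide
Product: 13 1,1-dimethoxy-1-(4-methoxyphenyl)but-3-yn-2-one, via magnesium hemiaminal chelate 12 (not isolated)
Conditions: THF, 0 °C → rt; inverse quench into aq NaHSO4, 0 °C
Reagents that add atoms: none
Why: Weinreb ketone synthesis: chelate 12 holds until the quench, so one ethynyl group is delivered; pouring into cold acid protonates the released N,O-dimethylhydroxylamine before it can add to the terminal ynone, and the slowly hydrolysing α-keto ketal survives the short contact.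

Step 7
Reactants: 7 1,4-dimethoxy-2-(3-methylbut-2-enyl)-1,3-bis(trimethylsilyloxy)buta-1,3-diene; 13 1,1-dimethoxy-1-(4-methoxyphenyl)but-3-yn-2-one
Product: 16 1-[2,4-dihydroxy-5-methoxy-3-(3-methylbut-2-enyl)phenyl]-2-(4-methoxyphenyl)ethane-1,2-dione, via cyclohexa-1,4-diene cycloadduct 14 (not isolated), via bis(trimethylsilyl) ketal arene 15 (not isolated)
Conditions: PhMe, rt → 60 °C; then 1 M HCl, THF, rt
Reagents that add atoms: water, O
Why: Normal-electron-demand Diels–Alder reaction of the trioxygenated diene 7 (in excess) with the electron-poor alkyne of 13, either concerted and strongly asynchronous or, at the polar extreme, a Mukaiyama–Michael addition followed by closure of the allenolate carbon onto the silyloxycarbenium carbon; both courses form C8–C7 and C5–C6 and give 14. The closest known reaction type is the cycloaromatisation of 1-alkoxy-1,3-bis(silyloxy)buta-1,3-dienes with alkynyl ketones and propiolates to acylresorcinols. Ring A is closed in the intermolecular [4+2] mode, four carbons from 7 and two from 13. The two sp3 carbons of 14 are not controlled and need not be, because 1,4-elimination of methanol (C5 methoxy group with the C8 hydrogen) erases both; C5 has no hydrogen, so this is the only way to aromatise, the C8 methoxy group stays and the C5 silyloxy oxygen becomes the phenol (15). The regioselectivity needed is bonding of C8 to the unsubstituted alkyne carbon: the two oxygens on C5 and the silyloxy group on C8a all raise the HOMO coefficient at C8 against one methoxy group pushing the other way, and the LUMO coefficient of the ynone is largest at its terminal carbon. The chemoselectivity needed is ring formation through C5 and C8, not Mukaiyama aldol addition or a [3+3] annulation through C4a; the absence of any Lewis acid and the ketal mask, which leaves a single carbonyl, secure it. Dilute HCl then cleaves both aryl silyl ethers and the ketal, whose ionisation is helped by the 4-methoxyphenyl group, at an acidity too low to add a phenol across the prenyl double bond.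

Step 8
Reactants: 16 1-[2,4-dihydroxy-5-methoxy-3-(3-methylbut-2-enyl)phenyl]-2-(4-methoxyphenyl)ethane-1,2-dione
Product: 18 dielsianone [1-(5-hydroxy-8-methoxy-2,2-dimethyl-2H-chromen-6-yl)-2-(4-methoxyphenyl)ethane-1,2-dione], via ortho-quinone methide 17 (not isolated)
Conditions: DDQ, PhMe, 80 °C
Reagents that add atoms: none
Why: Oxidative cyclisation of an ortho-prenylphenol with DDQ: hydride abstraction from the benzylic methylene and loss of the C8a hydroxyl proton give 17, whose thermal oxa-6π electrocyclisation forms O1–C2. The C5 hydroxyl is tied up in a hydrogen bond to the C6 carbonyl and the C8a hydroxyl, para to the acyl group, is the more acidic, so closure on the C8a oxygen is expected; a dry, non-nucleophilic solvent disfavours oxidative demethylation of the para-methoxyphenol.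

## Compound list

1 | methyl 4-methoxyacetoacetate (methyl 4-methoxy-3-oxobutanoate) | COCC(=O)CC(=O)OC | starting material
2 | prenyl bromide (1-bromo-3-methylbut-2-ene) | CC(C)=CCBr | starting material
3 | sodium (Z)-1,4-dimethoxy-4-oxobut-2-en-2-olate (sodium enolate of 1) | COC/C([O-])=C/C(=O)OC.[Na+] | intermediate (not isolated)
4 | methyl 2-(2-methoxyacetyl)-5-methylhex-4-enoate (racemic, one enantiomer drawn; the centre is enolisable and is lost in step 2) | COCC(=O)[C@@H](CC=C(C)C)C(=O)OC | intermediate
5 | methyl (2E)-4-methoxy-2-(3-methylbut-2-enyl)-3-(trimethylsilyloxy)but-2-enoate (one alkene isomer drawn) | COC/C(O[Si](C)(C)C)=C(/CC=C(C)C)C(=O)OC | intermediate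
6 | lithium 1,4-dimethoxy-2-(3-methylbut-2-enyl)-3-(trimethylsilyloxy)buta-1,3-dien-1-olate (one isomer drawn) | CO/C=C(\O[Si](C)(C)C)/C(CC=C(C)C)=C(/OC)[O-].[Li+] | intermediate (not isolated)
7 | (1Z,3Z)-1,4-dimethoxy-2-(3-methylbut-2-enyl)-1,3-bis(trimethylsilyloxy)buta-1,3-diene (one isomer drawn) | CO/C=C(\O[Si](C)(C)C)/C(CC=C(C)C)=C(/OC)O[Si](C)(C)C | intermediate
8 | methyl 4-methoxybenzoylformate (methyl 2-(4-methoxyphenyl)-2-oxoacetate) | COC(=O)C(=O)c1ccc(OC)cc1 | starting material
9 | methyl 2,2-dimethoxy-2-(4-methoxyphenyl)acetate | COC(=O)C(OC)(OC)c1ccc(OC)cc1 | intermediate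
10 | N,2,2-trimethoxy-2-(4-methoxyphenyl)-N-methylacetamide | CON(C)C(=O)C(OC)(OC)c1ccc(OC)cc1 | intermediate
11 | ethynylmagnesium bromide | C#C[Mg]Br | starting material
12 | bromomagnesium 2-[methoxy(methyl)amino]-1,1-dimethoxy-1-(4-methoxyphenyl)but-3-yn-2-olate (racemic, one enantiomer drawn) | C#C[C@](O[Mg]Br)(N(C)OC)C(OC)(OC)c1ccc(OC)cc1 | intermediate (not isolated)
13 | 1,1-dimethoxy-1-(4-methoxyphenyl)but-3-yn-2-one | C#CC(=O)C(OC)(OC)c1ccc(OC)cc1 | intermediate
14 | 1-[3,6-dimethoxy-5-(3-methylbut-2-enyl)-4,6-bis(trimethylsilyloxy)cyclohexa-1,4-dien-1-yl]-2,2-dimethoxy-2-(4-methoxyphenyl)ethan-1-one (racemic; the cis-3,6-dimethoxy isomer that follows from the drawn diene is shown; both centres vanish on aromatisation) | COc1ccc(C(OC)(OC)C(=O)C2=C[C@@H](OC)C(O[Si](C)(C)C)=C(CC=C(C)C)[C@]2(OC)O[Si](C)(C)C)cc1 | intermediate (not isolated)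
15 | 2,2-dimethoxy-1-[5-methoxy-3-(3-methylbut-2-enyl)-2,4-bis(trimethylsilyloxy)phenyl]-2-(4-methoxyphenyl)ethan-1-one | COc1ccc(C(OC)(OC)C(=O)c2cc(OC)c(O[Si](C)(C)C)c(CC=C(C)C)c2O[Si](C)(C)C)cc1 | intermediate (not isolated)
16 | 1-[2,4-dihydroxy-5-methoxy-3-(3-methylbut-2-enyl)phenyl]-2-(4-methoxyphenyl)ethane-1,2-dione | COc1ccc(C(=O)C(=O)c2cc(OC)c(O)c(CC=C(C)C)c2O)cc1 | intermediate
17 | (6Z)-5-hydroxy-2-methoxy-4-[2-(4-methoxyphenyl)-2-oxoacetyl]-6-(3-methylbut-2-enylidene)cyclohexa-2,4-dien-1-one (dimethylvinyl group syn to the ring carbonyl) | COc1ccc(C(=O)C(=O)C2=C(O)/C(=C/C=C(C)C)C(=O)C(OC)=C2)cc1 | intermediate (not isolated)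
18 | dielsianone, 1-(5-hydroxy-8-methoxy-2,2-dimethyl-2H-chromen-6-yl)-2-(4-methoxyphenyl)ethane-1,2-dione | COc1ccc(C(=O)C(=O)c2cc(OC)c3c(c2O)C=CC(C)(C)O3)cc1 | target

## Step count and least certain steps

Total: 8 steps. Longest linear sequence: 5 steps (1 → 4 → 5 → 7 → 16 → 18; the branch 8 → 9 → 10 → 13 → 16 → 18 is equally long).

**Step 7 (key step).** The fully substituted diene may close the ring too slowly, because the prenyl group on C4a and the bulky ketal-bearing acyl group crowd the C5–C6 bond. Protodesilylation of 7 back to 4, or conjugate addition without ring closure, could then win. A second risk is the work-up: too little acid leaves the ketal, too much adds a phenol across the prenyl double bond.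
The fallback sets out from 1 and 13 and rejoins the route at 18.
- Silylation of 1 (Me3SiCl, Et3N) should give methyl (E)-4-methoxy-3-(trimethylsilyloxy)but-2-enoate F1.
- LiN(iPr)2 and Me3SiCl should then give the prenyl-free diene 1,4-dimethoxy-1,3-bis(trimethylsilyloxy)buta-1,3-diene F2, which is less hindered.
- F2 and 13 under the conditions of step 7 should give 1-(2,4-dihydroxy-5-methoxyphenyl)-2-(4-methoxyphenyl)ethane-1,2-dione F3.
- Alkylation of its unchelated hydroxyl with 3-chloro-3-methylbut-1-yne (K2CO3, KI, acetone) should give 1-[2-hydroxy-5-methoxy-4-(2-methylbut-3-yn-2-yloxy)phenyl]-2-(4-methoxyphenyl)ethane-1,2-dione F4.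
- Heating F4 (o-xylene, 140 °C) should set off a propargyl Claisen rearrangement to the only free ortho carbon, a 1,5-hydrogen shift and oxa-6π closure, giving 18 directly, so that step 8 is not needed.

**Step 3.** The base may also remove a hydrogen from the doubly allylic prenyl methylene, silylation may occur partly on carbon, and the bis(trimethylsilyl) diene may hydrolyse during handling.
The fallback sets out from 4 and rejoins the route at 16. Double soft enolisation of 4 with tBuMe2SiOTf and Et3N (CH2Cl2, 0 °C → rt) uses no strong base. It should give 1,3-bis(tert-butyldimethylsilyloxy)-1,4-dimethoxy-2-(3-methylbut-2-enyl)buta-1,3-diene F5, which is sturdy enough to be purified. F5 then takes the place of 7 in step 7, with Bu4NF/AcOH before the dilute acid to cleave the aryl silyl ethers, and should give 16.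

**Step 6.** The released N,O-dimethylhydroxylamine may add to the terminal ynone during the quench, and the ynone may oligomerise on concentration.
The fallback sets out from 10 and rejoins the route at 13. Reduction of 10 with LiAlH4 (THF, −78 → 0 °C) should give 2,2-dimethoxy-2-(4-methoxyphenyl)acetaldehyde F6. Addition of 11 should give 1,1-dimethoxy-1-(4-methoxyphenyl)but-3-yn-2-ol F7 (racemic). Oxidation of F7 with Dess–Martin periodinane (NaHCO3, CH2Cl2) should give 13 under neutral, amine-free conditions.

**Step 8.** DDQ may over-oxidise the para-related C5–OH/C8–OMe pair towards a quinone, or closure may occur in part on the C5 oxygen.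
The fallback sets out from 16 and rejoins the route at 18. PhSeCl (CH2Cl2, −78 °C) should form a seleniranium ion on the prenyl alkene, which the free C8a hydroxyl opens at the tertiary carbon. This should give 1-[5-hydroxy-8-methoxy-2,2-dimethyl-3-(phenylselanyl)chroman-6-yl]-2-(4-methoxyphenyl)ethane-1,2-dione F8 (racemic). Oxidation at selenium with NaIO4 (NaHCO3, aqueous THF) and syn-elimination towards the benzylic C4 hydrogen should give 18 without any quinone oxidant.

## Further compounds

F1 | step 7 | methyl (E)-4-methoxy-3-(trimethylsilyloxy)but-2-enoate (one alkene isomer drawn) | COC/C(O[Si](C)(C)C)=C\C(=O)OC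
F2 | step 7 | (1Z,3Z)-1,4-dimethoxy-1,3-bis(trimethylsilyloxy)buta-1,3-diene (one isomer drawn) | CO/C=C(\O[Si](C)(C)C)/C=C(/OC)O[Si](C)(C)C
F3 | step 7 | 1-(2,4-dihydroxy-5-methoxyphenyl)-2-(4-methoxyphenyl)ethane-1,2-dione | COc1ccc(C(=O)C(=O)c2cc(OC)c(O)cc2O)cc1
F4 | step 7 | 1-[2-hydroxy-5-methoxy-4-(2-methylbut-3-yn-2-yloxy)phenyl]-2-(4-methoxyphenyl)ethane-1,2-dione | COc1ccc(C(=O)C(=O)c2cc(OC)c(OC(C)(C)C#C)cc2O)cc1
F5 | step 3 | (1Z,3Z)-1,3-bis(tert-butyldimethylsilyloxy)-1,4-dimethoxy-2-(3-methylbut-2-enyl)buta-1,3-diene (one isomer drawn) | CO/C=C(\O[Si](C)(C)C(C)(C)C)/C(CC=C(C)C)=C(/OC)O[Si](C)(C)C(C)(C)C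
F6 | step 6 | 2,2-dimethoxy-2-(4-methoxyphenyl)acetaldehyde | COc1ccc(C(OC)(OC)C=O)cc1
F7 | step 6 | 1,1-dimethoxy-1-(4-methoxyphenyl)but-3-yn-2-ol (racemic, one enantiomer drawn) | COc1ccc(C(OC)(OC)[C@@H](O)C#C)cc1
F8 | step 8 | 1-[5-hydroxy-8-methoxy-2,2-dimethyl-3-(phenylselanyl)chroman-6-yl]-2-(4-methoxyphenyl)ethane-1,2-dione (racemic, one enantiomer drawn) | COc1ccc(C(=O)C(=O)c2cc(OC)c3c(c2O)C[C@H]([Se]c2ccccc2)C(C)(C)O3)cc1
A1 | alternative 1 | 1-[8-methoxy-5-(methoxymethoxy)-2,2-dimethyl-2H-chromen-6-yl]-2-(4-methoxyphenyl)ethane-1,2-dione | COCOc1c(C(=O)C(=O)c2ccc(OC)cc2)cc(OC)c2c1C=CC(C)(C)O2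
A2 | alternative 1 | 8-methoxy-5-(methoxymethoxy)-2,2-dimethyl-2H-chromene | COCOc1ccc(OC)c2c1C=CC(C)(C)O2
A3 | alternative 1 | n-butyllithium | [Li]CCCC
A4 | alternative 1 | 1,4-dimethylpiperazine-2,3-dione | CN1CCN(C)C(=O)C1=O
A5 | alternative 1 | 4-methoxyphenylmagnesium bromide | COc1ccc([Mg]Br)cc1
A6 | alternative 2 | (E)-5-isopropoxy-4-methoxy-2-(4-methoxystyryl)phenol | COc1ccc(/C=C/c2cc(OC)c(OC(C)C)cc2O)cc1
A7 | alternative 2 | 3-isopropoxy-4-methoxy-4-[(1E,3E)-4-(4-methoxyphenyl)buta-1,3-dienyl]cyclobut-2-en-1-one (racemic, one enantiomer drawn) | COc1ccc(/C=C/C=C/[C@]2(OC)C(OC(C)C)=CC2=O)cc1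
A8 | alternative 3 | 1-(5-hydroxy-4,8-dimethoxy-2,2-dimethylchroman-6-yl)-2-(4-methoxyphenyl)ethane-1,2-dione (racemic, one enantiomer drawn) | COc1ccc(C(=O)C(=O)c2cc(OC)c3c(c2O)[C@@H](OC)CC(C)(C)O3)cc1
A9 | alternative 3 | 1-(3-formyl-2,4-dihydroxy-5-methoxyphenyl)-2-(4-methoxyphenyl)ethane-1,2-dione | COc1ccc(C(=O)C(=O)c2cc(OC)c(O)c(C=O)c2O)cc1
A10 | alternative 3 | Sc(OTf)3, scandium tris(trifluoromethanesulfonate) | [Sc+3].[O-]S(=O)(=O)C(F)(F)F.[O-]S(=O)(=O)C(F)(F)F.[O-]S(=O)(=O)C(F)(F)F
A11 | alternative 3 | trimethyl orthoformate | COC(OC)OC
A12 | alternative 3 | isobutene (2-methylpropene) | CC(C)=C
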